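**Compound numbers used throughout:** 1 nitrile, 2 ketimine salt, 3 trimethoxy ketone, 4 dimethoxy ketone, 5–7 enolates and chlorosilane, 8 silyl bis-enol ether, 9 diketone, 10/11 hydroxy ketones, 12 diol, 13 target.

## The problem

5-Methoxygalbelgin 13 is an oxolane (ring A) whose ring carbons C2–C5 are four contiguous stereocenters, all (S) and all-trans. C2 carries a 3,4-dimethoxyphenyl ring (ring B), C3 and C4 carry methyl groups, and C5 carries a 3,4,5-trimethoxyphenyl ring (ring C). Rings B and C differ by one methoxy group, so any undirected union of two arylpropanoid halves gives three products that differ by 30 mass units and would be hard to separate; the halves must be joined in a directed way. C3 and C4 carry only C–C and C–H bonds: they cannot be corrected once the ring exists, and they fix the absolute configuration. C2 and C5 are benzylic ether carbons para to a methoxy group: their C–O bonds can ionize, so they can be set late, trans to the neighbouring methyl groups. The feature that the key step uses is the local twofold axis through O1 and the midpoint of the C3–C4 bond: the two halves ArCH(O)–CH(CH3) are homochiral, and at the 1,4-diketone oxidation level C3 and C4 are α-carbons of two aryl ketones whose C–H bonds exchange under base, so one chiral catalyst can select both halves in the same sense from a stereorandom precursor. Strong or prolonged acid must be avoided (the benzylic cation can lose a proton to a styrene, which scrambles C3 or C4, or be captured by the other arene to give an aryltetralin), as must strong oxidants on the electron-rich rings; no protecting group is needed.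

## Retrosynthesis

**13 to 12.** The C2–O1 bond of 13 is cut, giving diol 12 (C1–C4 of 12 are C2–C5 of 13). This cut is preferred to C5–O1 because the cation next to ring B is stabilized by a conjugated para-methoxy group, whereas in ring C the 4-methoxy group is twisted out of plane by its two neighbours. A C–C cut of the ring would keep the ether and force the stereocenters to be made one at a time. 12 is acyclic and needs only three correct stereocenters, since C1 is lost in the cation. The forward reaction must ionize C1 selectively, close O4 onto it trans to the C2 methyl group, and stop before Friedel–Crafts or elimination pathways start.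

**12 to 9.** The C–H bonds that define the four stereocenters of 12 are cut: the two carbinol hydrogens are removed (back to ketones) and the two α-hydrogens are treated as exchangeable. This leads to diketone 9 as a mixture of all stereoisomers. It is preferred to a stereodefined diketone followed by plain reduction, because 9 has no stereocenter that needs control and 12 has four. The forward reaction must perform two hydrogenations with one catalyst, each coupled to a dynamic kinetic resolution of the adjacent α-carbon; hydroxy ketones 10 and 11 lie on the way.

**9 to 8.** The C2–C3 bond of 9 (C3–C4 of 13) is cut. Aryl–carbonyl cuts would need a preformed dimethylsuccinic unit and two acylations. A free cross-coupling of two propiophenone enolates would give symmetrical diketones beside 9. The two halves are therefore first joined through an O–Si–O bridge that is not in the target, in silyl bis-enol ether 8. The forward reaction is a one-electron oxidative coupling that can only be intramolecular and that loses the bridge in the same operation; it has no stereochemical task.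

**8 to 4 and 3.** The two Si–O bonds of 8 are cut, giving propiophenones 4 and 3 and a diisopropylsilylene unit. The forward reaction must place exactly one enolate of 4 on silicon (via 5 and 6) before the enolate of 3 (7) is added; an excess of the silylating reagent, removed before 7 arrives, ensures this. 4 is commercial.

**3 to 1.** The bond between the carbonyl carbon and the ethyl group of 3 is cut, back to commercial nitrile 1 and an ethyl nucleophile. Addition to a nitrile stops at the imine stage 2, so over-addition is excluded.

## Roads not taken

Alternative 1: The most obvious route cuts the C5–aryl bond and the C4–CH3 bond, back to lactone A1, (3S,4S,5S)-5-(3,4-dimethoxyphenyl)-3,4-dimethyloxolan-2-one. A1 would come from an auxiliary-controlled aldol or alkylation sequence and α-methylation trans to the β-methyl group. The forward key step is addition of ring C as an organometallic nucleophile to A1 and ionic hydrogenation of hemiketal A2 through its oxocarbenium ion. This is reliable but linear: the stereocenters are set one after another by relay, a stoichiometric auxiliary is carried, and eight or more steps are needed. It does not use the twofold pattern of 13, and the facial course of hydride delivery to the oxocarbenium ion must be right. The chosen plan sets all four centers in its last two steps from a precursor without stereochemical demands.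

Alternative 2: Both aryl–C bonds (C2–aryl and C5–aryl) are cut, back to the C2-symmetric anhydride A3, (3S,4S)-3,4-dimethyloxolane-2,5-dione, from oxidative dimerization of an auxiliary-bound propionate enolate. The forward key step uses the homotopic carbonyl groups of A3: ring B, added as an organomagnesium nucleophile, opens it to a single keto acid A4; the second aryl group, reduction and ring closure follow. This uses the same symmetry, but it sets C3/C4 at the start with two equivalents of auxiliary and needs seven to eight steps. It also carries α-keto stereocenters, which epimerize readily, through two additions of basic aryl metals. The chosen plan turns that same lability into the stereodefining event.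

Alternative 3: The C3–C4 bond and both C–O bonds are cut at once, back to the propenylarenes A5 (methyl isoeugenol) and A6 (isoelemicin) and water. The forward key step is one-electron oxidation of A5, attack of its radical cation on A6 at the β-carbons, and capture of the benzylic cation equivalents by water. It is the shortest conceivable route. However, the C–C bond forms between free, flat partners, so there is no handle for absolute configuration and no control of like/unlike selectivity at C3/C4. Homodimers such as A7 (racemic galbelgin) form beside the cross product and differ from it by one methoxy group. The chosen plan keeps the C3–C4 union of two arylpropanoid halves, but under a tether, and leaves the stereochemistry to a catalyst.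

Key step: step 4

Assumption: in step 4 the fast-reacting α-epimer is taken to be the one predicted by the Felkin–Anh model (hydride anti to the largest α-substituent); this fixes the choice of the (R),(R) catalyst and the descriptors of 10–12.

## Route

Step 1
Reactants: 1 3,4,5-trimethoxybenzonitrile
Product: 3 1-(3,4,5-trimethoxyphenyl)propan-1-one, via N-bromomagnesio ketimine 2 (not isolated)
Conditions: EtMgBr (1.5 equiv), THF, 0 °C to reflux; then 2 M aq HCl, rt
Reagents that add atoms: ethylmagnesium bromide, CC[Mg]Br; water, O
Why: Grignard addition to an aryl nitrile stops at the magnesium ketimide, which is hydrolysed to the ketone on acidic work-up, so no tertiary alcohol can form.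

Step 2
Reactants: 4 1-(3,4-dimethoxyphenyl)propan-1-one; 3 1-(3,4,5-trimethoxyphenyl)propan-1-one
Product: 8 {[(Z)-1-(3,4-dimethoxyphenyl)prop-1-en-1-yl]oxy}{[(Z)-1-(3,4,5-trimethoxyphenyl)prop-1-en-1-yl]oxy}di(propan-2-yl)silane, via dimethoxyphenyl lithium enolate 5 (not isolated), via chlorosilyl enol ether 6 (not isolated), via trimethoxyphenyl lithium enolate 7 (not isolated)
Conditions: 4, LiN(SiMe3)2, THF, −78 °C; cannulate into i-Pr2SiCl2 (3 equiv), −78 °C to rt; remove volatiles and excess i-Pr2SiCl2 in vacuo; then 7 (from 3, LiN(SiMe3)2, THF, −78 °C), −78 °C to rt
Reagents that add atoms: dichlorodi(propan-2-yl)silane, CC(C)[Si](Cl)(Cl)C(C)C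
Why: O-silylation of preformed lithium enolates (silyl enol ether formation); the excess of the hindered dichlorosilane gives one enoxy group per silicon, and its removal before 7 is added should give the unsymmetrical silaketal-type tether free of symmetrical bis-enol ethers. The (Z) geometry expected from these enolates is of no consequence later.

Step 3
Reactants: 8 silyl bis-enol ether
Product: 9 1-(3,4-dimethoxyphenyl)-2,3-dimethyl-4-(3,4,5-trimethoxyphenyl)butane-1,4-dione (like and unlike diastereomers, each racemic)
Conditions: (NH4)2Ce(NO3)6 (2.2 equiv), NaHCO3 (4 equiv), MeCN, −10 °C
Reagents that add atoms: none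
Why: Oxidative coupling of a silyl bis-enol ether: tetravalent cerium oxidizes one enol ether to its radical cation, which attacks the second enol ether through a seven-membered ring; a second oxidation and loss of the silicon bridge give the 1,4-diketone. The tether enforces 1:1 cross-coupling, and the two new stereocenters need no control because step 4 equilibrates them.

Step 4
Reactants: 9 diketone (stereoisomer mixture)
Product: 12 (1S,2S,3S,4S)-1-(3,4-dimethoxyphenyl)-2,3-dimethyl-4-(3,4,5-trimethoxyphenyl)butane-1,4-diol, via ring B carbinol hydroxy ketone 10 (not isolated), via ring C carbinol hydroxy ketone 11 (not isolated)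
Conditions: H2 (4 atm), trans-RuCl2[(R)-xylbinap][(R)-daipen] (1 mol %), KOt-Bu (0.5 equiv), i-PrOH/THF, 30 °C
Reagents that add atoms: none
Why: Proposed new method: KOt-Bu in i-PrOH reversibly enolizes both aryl ketones of 9, so all four stereoisomers interconvert, while the divalent ruthenium hydride of the diphosphine/diamine complex transfers hydride and proton to one C=O through the outer-sphere six-membered transition state known for aryl alkyl ketones. The closest known reaction types are the Noyori hydrogenation of configurationally labile α-branched ketones under basic conditions (dynamic kinetic resolution) and the catalyst-controlled double hydrogenation of 1,4-diaryl-1,4-diketones to C2-symmetric diols; new is their combination on an acyclic 2,3-dialkyl-1,4-diketone. No ring is closed. C1 and C4 (carbinol carbons) are set by the catalyst, which differentiates the aryl and alkyl flanks of the ketone and with the (R),(R) ligand pair should give (S)-1-arylalkanols. C2 and C3 are set by the rate difference between α-epimers: in the favoured transition state hydride enters anti to the large CH(CH3)C(O)Ar residue (Felkin–Anh), which for an (S)-carbinol means an (S)-α-carbon. After the first reduction (10 or 11) the reduced half is no longer enolizable whereas the α-carbon of the remaining ketone still is, so the second reduction repeats the same selection; because the two halves of 13 are homochiral, one catalyst serves both. The step needs epimerization to be faster than hydrogenation of the slow epimers, which the acidity of the aryl ketone α-hydrogens together with a high base loading and low hydrogen pressure should secure; chemoselectivity is given because 9 has no other reducible group.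

Step 5
Reactants: 12 diol
Product: 13 (2S,3S,4S,5S)-2-(3,4-dimethoxyphenyl)-3,4-dimethyl-5-(3,4,5-trimethoxyphenyl)oxolane (5-methoxygalbelgin)
Conditions: BF3·OEt2 (0.2 equiv), 4 Å molecular sieves, CH2Cl2, −40 to 0 °C; Et3N quench
Reagents that add atoms: none
Why: Acid-mediated SN1 cycloetherification of a benzylic 1,4-diol: the Lewis acid ionizes the C1–OH next to ring B (para-methoxy stabilized cation) faster than the C4–OH next to ring C, and O4 closes the five-membered ring by 5-exo attack on the planar cation. C5 of 13 keeps the (S) configuration set in step 4; the new stereocenter C2 is set trans to the C3 methyl group kinetically (aryl pseudo-equatorial in the envelope transition state) and thermodynamically, since re-ionization of the same C2–O1 bond should funnel any 2,3-cis isomer to the all-trans oxolane.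

## Compound list

1 | 3,4,5-trimethoxybenzonitrile | COc1cc(C#N)cc(OC)c1OC | starting material
2 | N-(bromomagnesio)-1-(3,4,5-trimethoxyphenyl)propan-1-imine | CCC(=N[Mg]Br)c1cc(OC)c(OC)c(OC)c1 | intermediate
3 | 1-(3,4,5-trimethoxyphenyl)propan-1-one | CCC(=O)c1cc(OC)c(OC)c(OC)c1 | intermediate
4 | 1-(3,4-dimethoxyphenyl)propan-1-one | CCC(=O)c1ccc(OC)c(OC)c1 | starting material
5 | lithium (Z)-1-(3,4-dimethoxyphenyl)prop-1-en-1-olate | C/C=C(\O[Li])c1ccc(OC)c(OC)c1 | intermediate
6 | chloro{[(Z)-1-(3,4-dimethoxyphenyl)prop-1-en-1-yl]oxy}di(propan-2-yl)silane | C/C=C(\O[Si](Cl)(C(C)C)C(C)C)c1ccc(OC)c(OC)c1 | intermediate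
7 | lithium (Z)-1-(3,4,5-trimethoxyphenyl)prop-1-en-1-olate | C/C=C(\O[Li])c1cc(OC)c(OC)c(OC)c1 | intermediate
8 | {[(Z)-1-(3,4-dimethoxyphenyl)prop-1-en-1-yl]oxy}{[(Z)-1-(3,4,5-trimethoxyphenyl)prop-1-en-1-yl]oxy}di(propan-2-yl)silane | C/C=C(\O[Si](C(C)C)(C(C)C)O/C(=C\C)c1cc(OC)c(OC)c(OC)c1)c1ccc(OC)c(OC)c1 | intermediate
9 | 1-(3,4-dimethoxyphenyl)-2,3-dimethyl-4-(3,4,5-trimethoxyphenyl)butane-1,4-dione (all stereoisomers) | COc1ccc(C(=O)C(C)C(C)C(=O)c2cc(OC)c(OC)c(OC)c2)cc1OC | intermediate
10 | (2RS,3S,4S)-4-(3,4-dimethoxyphenyl)-4-hydroxy-2,3-dimethyl-1-(3,4,5-trimethoxyphenyl)butan-1-one | COc1ccc([C@@H](O)[C@@H](C)C(C)C(=O)c2cc(OC)c(OC)c(OC)c2)cc1OC | intermediate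
11 | (2RS,3S,4S)-1-(3,4-dimethoxyphenyl)-4-hydroxy-2,3-dimethyl-4-(3,4,5-trimethoxyphenyl)butan-1-one | COc1ccc(C(=O)C(C)[C@H](C)[C@H](O)c2cc(OC)c(OC)c(OC)c2)cc1OC | intermediate
12 | (1S,2S,3S,4S)-1-(3,4-dimethoxyphenyl)-2,3-dimethyl-4-(3,4,5-trimethoxyphenyl)butane-1,4-diol | COc1ccc([C@@H](O)[C@@H](C)[C@H](C)[C@H](O)c2cc(OC)c(OC)c(OC)c2)cc1OC | intermediate
13 | (2S,3S,4S,5S)-2-(3,4-dimethoxyphenyl)-3,4-dimethyl-5-(3,4,5-trimethoxyphenyl)oxolane (5-methoxygalbelgin) | COc1ccc([C@H]2O[C@H](c3cc(OC)c(OC)c(OC)c3)[C@@H](C)[C@@H]2C)cc1OC | target

## Step count and risks

Total: 5 steps. Longest linear sequence: 5 steps (1 → 3 → 8 → 9 → 12 → 13); ketone 4 enters in step 2.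

**Step 4 (key step, proposed new method).** What may go wrong is α-epimerization that is too slow relative to hydrogenation, or too small a rate difference between the α-epimers. Either gives poor diastereoselection at C2/C3 of 12 although the carbinol centers are set. Because step 5 retains C4 of 12, a diol with wrong α-carbons ends as a diastereomer of 13 and not as its enantiomer, so leakage costs yield and not enantiomeric purity. A reversed α-preference would call for the enantiomeric catalyst and would leave the ring C carbinol with a configuration that mild step 5 conditions do not correct.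

The fallback uses known chemistry, sets out from 9 and returns at 12. 9 is equilibrated with DBU and the racemic like diastereomer, rac-(2S,3S)-1-(3,4-dimethoxyphenyl)-2,3-dimethyl-4-(3,4,5-trimethoxyphenyl)butane-1,4-dione F1, is separated by crystallization or chromatography; the unlike isomer goes back to the equilibration. F1 is reduced under non-enolizing, reagent-controlled conditions with (−)-B-chlorodiisopinocampheylborane (THF, −25 °C to rt, diethanolamine work-up), which should turn both ketones of either enantiomer into (S)-carbinols. The (2S,3S) half gives 12; the (2R,3R) half gives (1S,2R,3R,4S)-1-(3,4-dimethoxyphenyl)-2,3-dimethyl-4-(3,4,5-trimethoxyphenyl)butane-1,4-diol F2, a diastereomer removed by chromatography. At most half of F1 reaches 12.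

**Step 3.** What may go wrong is oxidation of the electron-rich aryl rings by tetravalent cerium, or hydrolysis of the Si–O bonds before coupling, which returns 3 and 4. If step 2 has scrambled the enoxy groups on silicon, symmetrical diketones also form.

The fallback sets out from 3 and 4, returns at 9, and replaces steps 2 and 3 together. 3 is brominated at the α-carbon (CuBr2, EtOAc/CHCl3, reflux) to racemic 2-bromo-1-(3,4,5-trimethoxyphenyl)propan-1-one F3, which C-alkylates lithium enolate 5 (made from 4 as in step 2; THF/DMPU, −78 to 0 °C). Halogen transfer between enolate and bromo ketone can give some symmetrical diketone, which is why this two-electron union is the second choice.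

**Step 5.** What may go wrong is capture of the benzylic cation by the trimethoxyphenyl ring (Friedel–Crafts closure to an aryltetralin), loss of a proton to a styrene with scrambling of C3, or incomplete trans selectivity if the reaction is stopped early.

The fallback sets out from 12 and returns at 13; it replaces acid-catalysed, reversible dehydration by a base-buffered, irreversible closure. 12 is treated with MsCl (1.1 equiv) and Et3N in CH2Cl2 at −20 °C to rt. The benzylic sulfonate, (1S,2S,3S,4S)-1-(3,4-dimethoxyphenyl)-4-hydroxy-2,3-dimethyl-4-(3,4,5-trimethoxyphenyl)butyl methanesulfonate F4, is not isolated: it ionizes at once and the cation is captured by the remaining hydroxyl group, with no acid present to reopen the ring or to drive arene alkylation.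

## Further compounds

F1 | step 4 | rac-(2S,3S)-1-(3,4-dimethoxyphenyl)-2,3-dimethyl-4-(3,4,5-trimethoxyphenyl)butane-1,4-dione (one enantiomer drawn) | COc1ccc(C(=O)[C@@H](C)[C@H](C)C(=O)c2cc(OC)c(OC)c(OC)c2)cc1OC
F2 | step 4 | (1S,2R,3R,4S)-1-(3,4-dimethoxyphenyl)-2,3-dimethyl-4-(3,4,5-trimethoxyphenyl)butane-1,4-diol | COc1ccc([C@@H](O)[C@H](C)[C@@H](C)[C@H](O)c2cc(OC)c(OC)c(OC)c2)cc1OC
F3 | step 3 | 2-bromo-1-(3,4,5-trimethoxyphenyl)propan-1-one (racemic) | CC(Br)C(=O)c1cc(OC)c(OC)c(OC)c1
F4 | step 5 | (1S,2S,3S,4S)-1-(3,4-dimethoxyphenyl)-4-hydroxy-2,3-dimethyl-4-(3,4,5-trimethoxyphenyl)butyl methanesulfonate | COc1ccc([C@@H](OS(C)(=O)=O)[C@@H](C)[C@H](C)[C@H](O)c2cc(OC)c(OC)c(OC)c2)cc1OC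
A1 | alternative 1 | (3S,4S,5S)-5-(3,4-dimethoxyphenyl)-3,4-dimethyloxolan-2-one | COc1ccc([C@H]2OC(=O)[C@@H](C)[C@@H]2C)cc1OC
A2 | alternative 1 | (2RS,3S,4S,5S)-5-(3,4-dimethoxyphenyl)-3,4-dimethyl-2-(3,4,5-trimethoxyphenyl)oxolan-2-ol | COc1ccc([C@H]2OC(O)(c3cc(OC)c(OC)c(OC)c3)[C@@H](C)[C@@H]2C)cc1OC
A3 | alternative 2 | (3S,4S)-3,4-dimethyloxolane-2,5-dione | C[C@@H]1C(=O)OC(=O)[C@H]1C
A4 | alternative 2 | (2S,3S)-4-(3,4-dimethoxyphenyl)-2,3-dimethyl-4-oxobutanoic acid | COc1ccc(C(=O)[C@@H](C)[C@H](C)C(=O)O)cc1OC
A5 | alternative 3 | (E)-1,2-dimethoxy-4-(prop-1-en-1-yl)benzene (methyl isoeugenol) | C/C=C/c1ccc(OC)c(OC)c1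
A6 | alternative 3 | (E)-1,2,3-trimethoxy-5-(prop-1-en-1-yl)benzene (isoelemicin) | C/C=C/c1cc(OC)c(OC)c(OC)c1
A7 | alternative 3 | rac-(2S,3S,4S,5S)-2,5-bis(3,4-dimethoxyphenyl)-3,4-dimethyloxolane (racemic galbelgin, one enantiomer drawn) | COc1ccc([C@H]2O[C@H](c3ccc(OC)c(OC)c3)[C@@H](C)[C@@H]2C)cc1OC
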